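**Strategy.** The dihydrofuran ring is opened across O1–C7a and C2–C3, which leads back to 5-acetyl-2-fluorobenzaldehyde and a γ-silyloxy methallyl borane. The plan exploits two features: C2 and C3 form a syn-1,2-dioxygenated pair in which C2 is also allylic to the propenyl unit, and C7a lies para to the C5 side-chain carbon, which as an acetyl group activates a fluoride at C7a. In one flask, Brown-type oxyallylboration of the aldehyde forms C2–C3 and sets both ring stereocentres, and fluoride then unmasks the C2 oxygen, which closes the furan ring by substitution at C7a. Ketone reduction, double acylation and allylic oxidation finish the route.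

Key step: step 3

Remark on the chemistry: the descriptors (2R,3R) correspond to the cis arrangement of the C2 propenyl unit and the C3 ester. Compounds 1 and 4, tributyl(1-ethoxyvinyl)stannane, (−)-Ipc2BOMe [from (+)-α-pinene], 3-methylbutanoic anhydride and RuCl[(R,R)-TsDPEN](p-cymene) are taken as purchased.

Step 1
Reactants: 1 5-bromo-2-fluorobenzaldehyde
Product: 3 5-acetyl-2-fluorobenzaldehyde, via enol ether 2 (not isolated)
Conditions: tributyl(1-ethoxyvinyl)stannane, Pd(PPh3)4 (cat.), toluene, 100 °C; then 1 M HCl, THF, rt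
Reagents that add atoms: tributyl(1-ethoxyvinyl)stannane, C=C(OCC)[Sn](CCCC)(CCCC)CCCC; water, O
Why: Stille coupling of the aryl bromide tolerates the aldehyde and the fluoride, and mild acid hydrolysis of the enol ether should unveil the methyl ketone that later activates the fluoride para to it.

Step 2
Reactants: 4 2-methylprop-2-en-1-ol
Product: 5 tert-butyl(dimethyl)[(2-methylprop-2-en-1-yl)oxy]silane
Conditions: TBSCl, imidazole, DMF, 0 °C → rt
Reagents that add atoms: tert-butyldimethylsilyl chloride, CC(C)(C)[Si](C)(C)Cl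
Why: Imidazole-promoted silylation of a primary allylic alcohol is a routine protection and gives the ether whose oxygen-bearing carbon becomes C2.

Step 3
Reactants: 3 5-acetyl-2-fluorobenzaldehyde; 5 tert-butyl(dimethyl)[(2-methylprop-2-en-1-yl)oxy]silane
Product: 8 (2R,3R)-1-[3-hydroxy-2-(prop-1-en-2-yl)-2,3-dihydro-1-benzofuran-5-yl]ethan-1-one, via allylborane 6 (not isolated), via borinate 7 (not isolated)
Conditions: 5, sBuLi, THF, −78 °C; (−)-Ipc2BOMe, −78 °C; BF3·OEt2 then 3, −78 °C; TBAF (excess), THF/DMF, −78 → 45 °C; H2O2, pH 7 buffer, 0 °C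
Reagents that add atoms: none
Why: sBuLi removes an oxygen-adjacent allylic proton of 5, the chelated Z-oxyallyllithium is trapped at its γ-carbon by (−)-Ipc2BOMe, BF3·OEt2 frees allylborane 6, and 6 adds to the aldehyde of 3 (not to its ketone, which is far less reactive at −78 °C) through a closed six-membered chair transition state, forming C2–C3 in borinate 7. The closest known reaction type is the Brown γ-alkoxyallylboration of aldehydes, followed here in the same flask by fluoride desilylation and intramolecular nucleophilic aromatic substitution of a para-acyl fluoroarene. The isopinocampheyl groups from (+)-α-pinene direct the allyl unit to the Si face of the aldehyde and so set C3 as R, and the Z enol-ether geometry, which holds the silyloxy group axial in the chair, sets C2 as R, that is, the syn pattern that becomes the cis ring. TBAF then cleaves the O–Si bond (or the C3 alkoxide first takes the silyl group by a 1,2 oxygen-to-oxygen shift; both paths end in the C2 alkoxide), and this alkoxide attacks C7a in a 5-exo addition–elimination through a Meisenheimer intermediate stabilised by the para acetyl group, forming O1–C7a with loss of fluoride. Only the C2 oxygen can close a five-membered ring (the C3 oxygen would give a four-membered one), neither stereocentre is touched in the closure, and the buffered peroxide work-up cleaves the B–O and B–C bonds of the boron residue.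

Step 4
Reactants: 8 (2R,3R)-1-[3-hydroxy-2-(prop-1-en-2-yl)-2,3-dihydro-1-benzofuran-5-yl]ethan-1-one
Product: 9 (2R,3R)-5-[(1R)-1-hydroxyethyl]-2-(prop-1-en-2-yl)-2,3-dihydro-1-benzofuran-3-ol
Conditions: RuCl[(R,R)-TsDPEN](p-cymene) (cat.), HCO2Na, H2O/MeOH, 40 °C
Reagents that add atoms: none
Why: Noyori-type asymmetric transfer hydrogenation should deliver hydride to the Si face of the aryl methyl ketone under control of the (R,R)-diamine ligand, setting the side-chain carbinol as R at near-neutral pH while the alkene and the C3 alcohol stay untouched.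

Step 5
Reactants: 9 (2R,3R)-5-[(1R)-1-hydroxyethyl]-2-(prop-1-en-2-yl)-2,3-dihydro-1-benzofuran-3-ol
Product: 10 (1R)-1-[(2R,3R)-3-(3-methylbutanoyloxy)-2-(prop-1-en-2-yl)-2,3-dihydro-1-benzofuran-5-yl]ethyl 3-methylbutanoate
Conditions: (iBuCO)2O, Et3N, DMAP (cat.), CH2Cl2, 0 °C → rt
Reagents that add atoms: 3-methylbutanoic anhydride, CC(C)CC(=O)OC(=O)CC(C)C
Why: DMAP-catalysed acyl transfer esterifies both secondary benzylic alcohols in one operation at oxygen only, so all three stereocentres are retained.

Step 6
Reactants: 10 (1R)-1-[(2R,3R)-3-(3-methylbutanoyloxy)-2-(prop-1-en-2-yl)-2,3-dihydro-1-benzofuran-5-yl]ethyl 3-methylbutanoate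
Product: 12 (2R,3R)-5-[(1R)-1-(3-methylbutanoyloxy)ethyl]-2-(3-oxoprop-1-en-2-yl)-2,3-dihydro-1-benzofuran-3-yl 3-methylbutanoate, via allylic alcohol 11 (not isolated)
Conditions: SeO2 (0.5 equiv), tBuOOH, CH2Cl2, rt; then MnO2, CH2Cl2, rt
Reagents that add atoms: selenium dioxide, O=[Se]=O; tert-butyl hydroperoxide, CC(C)(C)OO
Why: Riley oxidation (ene reaction, then 2,3-sigmatropic shift) should functionalise the methyl group of the 1,1-disubstituted alkene, since the only other allylic hydrogen is the hindered, oxygen-deactivated C2 methine, and MnO2 then carries the allylic alcohol fraction 11 on to the conjugated aldehyde without touching the esters or the stereocentres.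

**Compound list**

1 | 5-bromo-2-fluorobenzaldehyde | O=Cc1cc(Br)ccc1F | starting material
2 | 5-(1-ethoxyethenyl)-2-fluorobenzaldehyde | C=C(OCC)c1ccc(F)c(C=O)c1 | intermediate
3 | 5-acetyl-2-fluorobenzaldehyde | CC(=O)c1ccc(F)c(C=O)c1 | intermediate
4 | 2-methylprop-2-en-1-ol | C=C(C)CO | starting material
5 | tert-butyl(dimethyl)[(2-methylprop-2-en-1-yl)oxy]silane | C=C(C)CO[Si](C)(C)C(C)(C)C | intermediate
6 | [(2Z)-3-{[tert-butyl(dimethyl)silyl]oxy}-2-methylprop-2-en-1-yl]bis(isopinocampheyl)borane, isopinocampheyl groups from (+)-α-pinene | C(/C(C)=C\O[Si](C)(C)C(C)(C)C)B([C@@H]1C[C@@H]2C[C@H]([C@H]1C)C2(C)C)[C@@H]1C[C@@H]2C[C@H]([C@H]1C)C2(C)C | intermediate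
7 | (1R,2R)-1-(5-acetyl-2-fluorophenyl)-2-{[tert-butyl(dimethyl)silyl]oxy}-3-methylbut-3-en-1-yl bis(isopinocampheyl)borinate | CC(=O)c1ccc(F)c(c1)[C@@H](OB([C@@H]1C[C@@H]2C[C@H]([C@H]1C)C2(C)C)[C@@H]1C[C@@H]2C[C@H]([C@H]1C)C2(C)C)[C@H](O[Si](C)(C)C(C)(C)C)C(C)=C | intermediate
8 | (2R,3R)-1-[3-hydroxy-2-(prop-1-en-2-yl)-2,3-dihydro-1-benzofuran-5-yl]ethan-1-one (cis) | C=C(C)[C@H]1Oc2ccc(C(C)=O)cc2[C@H]1O | intermediate
9 | (2R,3R)-5-[(1R)-1-hydroxyethyl]-2-(prop-1-en-2-yl)-2,3-dihydro-1-benzofuran-3-ol | C=C(C)[C@H]1Oc2ccc([C@@H](C)O)cc2[C@H]1O | intermediate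
10 | (1R)-1-[(2R,3R)-3-(3-methylbutanoyloxy)-2-(prop-1-en-2-yl)-2,3-dihydro-1-benzofuran-5-yl]ethyl 3-methylbutanoate | C=C(C)[C@H]1Oc2ccc([C@@H](C)OC(=O)CC(C)C)cc2[C@H]1OC(=O)CC(C)C | intermediate
11 | (1R)-1-[(2R,3R)-2-(3-hydroxyprop-1-en-2-yl)-3-(3-methylbutanoyloxy)-2,3-dihydro-1-benzofuran-5-yl]ethyl 3-methylbutanoate | C=C(CO)[C@H]1Oc2ccc([C@@H](C)OC(=O)CC(C)C)cc2[C@H]1OC(=O)CC(C)C | intermediate
12 | (2R,3R)-5-[(1R)-1-(3-methylbutanoyloxy)ethyl]-2-(3-oxoprop-1-en-2-yl)-2,3-dihydro-1-benzofuran-3-yl 3-methylbutanoate | C=C(C=O)[C@H]1Oc2ccc([C@@H](C)OC(=O)CC(C)C)cc2[C@H]1OC(=O)CC(C)C | target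

**Totals.** Total step count: 6. Longest linear sequence: 5 steps (steps 1, 3, 4, 5, 6); step 2 is a one-step branch.

**Steps most likely to fail**

Step 3. The lithiated silyl ether may suffer silyl migration from oxygen to carbon or deprotonation at the methyl group instead of the oxygen-bearing carbon, and ring closure may stall while boron residues bind the fluoride. The fallback separates the two bond formations and uses an acetal in place of the silyl group. It sets out from 4 and 3. Compound 4 with MOMCl and iPr2NEt in CH2Cl2 should give 3-(methoxymethoxy)-2-methylprop-1-ene F1. F1 under the same sBuLi / (−)-Ipc2BOMe / BF3·OEt2 protocol with 3, with buffered H2O2 work-up, should give isolated (1R,2R)-1-(5-acetyl-2-fluorophenyl)-2-(methoxymethoxy)-3-methylbut-3-en-1-ol F2. HCl in MeOH should then free (1R,2R)-1-(5-acetyl-2-fluorophenyl)-3-methylbut-3-ene-1,2-diol F3, and K2CO3 in DMF at 60 °C should close the ring by substitution of the fluoride, coming back to the route at 8.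

Step 6. The oxidation may attack the wrong allylic position, stall at the alcohol stage, or ionise the two benzylic esters through acidic selenium species. The fallback sets out from 10. Dye-sensitised photo-oxygenation (O2, tetraphenylporphyrin, visible light, CH2Cl2; Schenck ene reaction) should give the primary allylic hydroperoxide (1R)-1-[(2R,3R)-2-(3-hydroperoxyprop-1-en-2-yl)-3-(3-methylbutanoyloxy)-2,3-dihydro-1-benzofuran-5-yl]ethyl 3-methylbutanoate F4. Dehydration of F4 with Ac2O and pyridine (Kornblum–DeLaMare-type elimination) should come back to the route at 12.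

Step 4. Turnover may be slow and facial selectivity lower with the electron-rich para-alkoxy aryl ketone, and reversible dehydrogenation at the benzylic C3 carbinol could erode the C2/C3 configuration. The fallback sets out from 8 and replaces the ruthenium catalyst by an (R)-selective NADPH-dependent ketoreductase (alcohol dehydrogenase class) with isopropanol cofactor recycling in pH 7 buffer and DMSO co-solvent. It should come back to the route at 9 and makes no compound outside the list (entry F0).

**Further compounds**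

F1 | step 3 | 3-(methoxymethoxy)-2-methylprop-1-ene | C=C(C)COCOC
F2 | step 3 | (1R,2R)-1-(5-acetyl-2-fluorophenyl)-2-(methoxymethoxy)-3-methylbut-3-en-1-ol | CC(=O)c1ccc(F)c(c1)[C@@H](O)[C@H](OCOC)C(C)=C
F3 | step 3 | (1R,2R)-1-(5-acetyl-2-fluorophenyl)-3-methylbut-3-ene-1,2-diol | CC(=O)c1ccc(F)c(c1)[C@@H](O)[C@H](O)C(C)=C
F4 | step 6 | (1R)-1-[(2R,3R)-2-(3-hydroperoxyprop-1-en-2-yl)-3-(3-methylbutanoyloxy)-2,3-dihydro-1-benzofuran-5-yl]ethyl 3-methylbutanoate | C=C(COO)[C@H]1Oc2ccc([C@@H](C)OC(=O)CC(C)C)cc2[C@H]1OC(=O)CC(C)C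
F0 | step 4 | none | none
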